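J, the catalyst, is the charge to follow in this flask, and the quantity to carry is what it does to the excess of E over Z among what is left.

all flasks: Z 0.22 M; E 0.22 M
- eta: G 1 equiv; J 0.43 mol%; run made earlier
- gamma: G 4 equiv; J 0.43 mol%; run made earlier
- beta: G 2 equiv; J 0.21 mol%; run made earlier
- flask: G 2.00 equiv; J 0.43 mol%; time 1.0 h

- eta (time / min: Z / %, E / %): 6.00: 47.5, 49.3; 12.0: 45.4, 47.7; 20.0: 42.9, 44.9; 25.0: 41.7, 43.2; 30.0: 39.8, 41.9; 40.0: 36.7, 38.7
- gamma (time / min: Z / %, E / %): 2.50: 49.6, 49.9; 8.00: 47.4, 48.2; 12.0: 45.0, 47.6; 20.0: 42.6, 45.0; 30.0: 39.9, 41.9; 40.0: 36.7, 39.0
- beta (time / min: Z / %, E / %): 8.00: 46.7, 48.6; 15.0: 44.1, 46.5; 20.0: 42.1, 45.8; 30.0: 39.0, 43.0; 40.0: 36.4, 40.6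

(standard deviation of a reading: 0.3 percentage points)

- D is single-handed; Z and E are mirror images of each other, charged as a racemate, each of them at the stated concentration
- solid, in amounts per volume of the solution: G
- at the start none of G is in solution
- an excess is the difference of the two amounts in percent of their sum
- an excess is below zero if the other one leads
- the handed part of D does not stay in what it makes, so the products of the two hands are mirror images too

* part of the Z and E charged together that has reacted at 1.0 h
* excess of Q over L in the product at 1.0 h
* excess of E over Z among what is left of the two at 1.0 h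

At 40.0 min the beta run, with 0.21 mol% of J, shows an excess of 5.45%, and at the same time the gamma and eta runs, with 0.43 mol%, show smaller ones, 3.04% and 2.65%. Beta also differs in G, but its 2 equiv lies between the 1 equiv of eta and the 4 equiv of gamma, and those two excesses differ by less than either differs from beta, so you may read the step to beta as a step in J. This flask has more J than beta, so your first bracket, as an estimate, runs from zero up to the beta reading.

To tighten it, go to powers of ten. From beta to full loading, J rises by 0.311 in the logarithm, and the excess falls by 0.282. The two steps are close, as in a dynamic kinetic resolution, where the reaction pulls Z and E apart while J brings them back. So take the excess-loading product, the excess as a fraction times the loading of J, read from beta as 0.011 mol%.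

For this flask it gives 2.66%, if the excess stays level up to 1.0 h. One excess carries a scatter of about 0.560%, so 2 such widths each way give a bracket from 1.54% to 3.78%.

The forecast gives 35% reacted, 43% of Q over L and 2.8% of E over Z, holding that “The remaining excess stays at steady state”, and that last value lies inside your bracket.

The flask gives 35.0% reacted, 1.78% of Q over L and 3.49% of E over Z, and this last value lies inside the bracket.

    Z + J ⇌ E + J, rate k1*[J]*[Z] forward; the back reaction follows from the equilibrium constant (k = 0.960 M⁻¹ s⁻¹)
    G ⇌ D, rate k2*(cs2 - [D]) while solid is left; crystals form when [D] > cs2 (solubility = 16.0 mM, k = 0.00700 s⁻¹)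
    Q ⇌ L (k = 0.00320 s⁻¹)
    D + E → L (k = 0.00660 M⁻¹ s⁻¹)
    D + Z → Q (k = 0.0190 M⁻¹ s⁻¹)

At 1.00 h the relaxation half-life of Z and E through J, both ways together, is 0.106 h, shorter than the run of 1.0 h. The flask's excess times its loading is 0.015 mol%, against the 0.011 mol% read from beta. In the neighbour with 0.17 mol% of J, the product 0.011 mol% gives an excess of 6.74%, and the computed result for that flask is 7.95%.

The runs were computed on assumed constants; scatter was added.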